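Pitfall: alder's Z level is no yield of the chemistry. It records how much L stood beside E.

| setting | alder | larch | ash | maple | north-east | south | north | west | north-west |
|---|---|---|---|---|---|---|---|---|---|
| Q | 0.10 M | 0.14 M | 0.22 M | 0.10 M | 0.10 M (fed, over 25 min) | 0.10 M (fed, over 2.5 min) | 0.10 M | 0.10 M | 0.10 M |
| E | 0.12 M | 0.12 M | 0.12 M | 0.060 M | 0.120 M | 0.120 M | 0.120 M (fed, over 25 min) | 0.120 M | 0.120 M (in portions, 5, over 25 min) |
| remark | run made earlier | run made earlier | run made earlier | run made earlier | all else is in the flask from the start; the feed brings no volume worth counting | all else is in the flask from the start; the feed brings no volume worth counting | all else is in the flask from the start; the feed brings no volume worth counting | everything together at the start | first portion at the start, last at 25 min |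
| time |  |  |  |  | 40 min | 40 min | 40 min | 40 min | 40 min |

- alder (time / min: Z / %, Q / %): 2.00: 21.4, 0.9; 4.00: 28.9, 1.0; 10.0: 35.8, 0; 25.0: 40.1, 0
- larch (time / min: Z / %, Q / %): 3.00: 22.6, 0; 8.00: 30.5, 0.9; 15.0: 33.2, 1.0; 40.0: 34.5, 0
- ash (time / min: Z / %, Q / %): 10.0: 23.4, 0.1; 20.0: 25.5, 0; 30.0: 26.1, 0.6; 40.0: 25.7, 1.1
- maple (time / min: Z / %, Q / %): 5.00: 17.8, 0.8; 15.0: 22.3, 0; 25.0: 24.7, 0; 40.0: 25.0, 0.3

(scatter of a reading: 0.5 percentage points)

- percentages count the Q that a species holds: one X counts as two
- on the list of suspects stand: Q -> L; E + L -> Z; 2 L -> X; E <-> D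

* which flask leads in amount of Z, in percent of the Q charged ("all alike" within 1.5 percentage points) (north-east / south / north / west / north-west / all alike)
* how much Z is there at the end, in percent of the Q charged: north-east
* how much Z is there at the end, in percent of the Q charged: south
* how much Z is there at the end, in percent of the Q charged: north
* how much Z is there at the end, in percent of the Q charged: west
* how much Z is there at the end, in percent of the Q charged: north-west

On the list of suspects, Q gives L, E + L gives Z, two L give X, and E exchanges with D.

1. Alder's Q reads 0.9% at 2.00 min, so the reckoning takes L to start at the charge L₀. L then leaves by two exits: a[L] to Z, with a = k[E] pseudo-first-order, and b[L]² to X.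

2. Alder's level, put into the formula of step 5, suggests L× = a/b = 0.0250 M, the crossover level of L at which both exits run equally. The selectivity to Z at any moment is L×/(L× + [L]).

3. The initial share is 20.0%. Alder's 4.00 min reading gives a = 0.196 min⁻¹.

4. The knee, where L meets L×, comes at 2.39 min, with Z at 22.9%.

5. The level is u ln(1 + 1/u), with u = L×/L₀. Set on alder, it gives 40.2% there (read 40.1%), and the same L× then gives 33.7% for larch (read 34.5%) and 25.9% for ash (read 25.7%). With L× halved, maple reckons 27.5% but reads 25.0%, lower, so maple's L× reads below half of alder's.

6. North-east feeds f = 0.004000 M min⁻¹, and the steady L solves f = a[L](1 + [L]/L×), giving 0.01329 M and a share of 65.3%. With L× and a halved, L is 0.01716 M and the share 42.1%. North-east's Z should lie between these two shares.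

7. In north, L× climbs from zero with the E fed while L falls as 1/(bt). They cross at t× = √(tf/a) = 11.3 min, with Z near L×·t×/tf = 0.01128 M, which is 11.3% of the charge.

The forecast gives north-east 54% (47% to 62%), south 43.5%, north 16%, west 41% and north-west 21%, with the words “North-east keeps L low”.

The flasks end at north-east 56.7%, south 42.6%, north 13.4%, west 41.2% and north-west 17.1%.

    Q → L (k = 0.0600 s⁻¹)
    E + L → Z (k = 0.0380 L mol⁻¹ s⁻¹)
    2 L → X (k = 0.0660 L mol⁻¹ s⁻¹)
    E ⇌ D (K = 0.450, k = 0.00340 s⁻¹)

At 25.0 min, north-east holds E at 41.1% of its charge, so L× is 0.01418 M beside L at 0.01613 M. That gives a share of 46.8%, and between 20.0 min and that moment Z and X gained 9.5 percentage points and 9.9 points. North-east's lead of 43 points over north comes from the loss of 2 L to X acting together with the return of D to E: it stands at −1 point without that loss and at 1.2 points without that return. North's reckoned Z contains no Q charge. Its neighbour with 0.25 M of Q ends at 0.01518 M of Z, against 0.01344 M in north.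

All runs are simulated for an exercise, and the scatter is random.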